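All constants are those of an exercise; the result is computed.

A small charge of electrophile has to be turned over almost completely within the run, so reckon how much nucleophile that takes.

electrophile 0.050 M; time 1.5 min

    nucleophile + acid set free ⇌ protonated nucleophile, settled at all times (K1 = 31000 L mol⁻¹)
    2 nucleophile → self-condensation product (k2 = 2.36 L mol⁻¹ s⁻¹)
    electrophile + nucleophile → acid set free + target (k3 = 28.3 L mol⁻¹ s⁻¹)

- the concentration of nucleophile at which the part of the electrophile that has reacted at 1.5 min is just 95%, in M

The electrophile's rate is k3·N·E, with N the free nucleophile and E the electrophile, so its rate follows N. To reach the wanted level in run time t, N must average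

N̄ = −ln(1 − 95%)/(k3·t) = 0.00118 M

Now climb the ladder. First comes proton transfer, held at balance: protonated nucleophile stands to free acid as K1·N̄ = 36.5, so nearly all the acid is caught, and protonated nucleophile is the nucleophile's resting state. Each turn therefore costs two nucleophile, one coupled and one caught:

D = 2 × 95% × cA = 0.0950 M

Call D the demand, two nucleophile for each electrophile turned over.

Next comes coupling: with nucleophile near D, the electrophile lasts about 1/(k3·D) = 0.372 s. Self-condensation has, at that level, a half-life 1/(2·k2·D) = 2.23 s, which is longer than the electrophile's time; leave it out and expect a low figure. Both times hold only with N near D, and the run of 90 s is far longer than either, so reckon the rest of the run at low N, with N̄ left over once the demand is met. Charge D + N̄: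

0.0962 M

The forecast gave 0.101 M, within 0.0995 M to 0.1025 M, on this ground: "Each electrophile that reacts uses one nucleophile and frees one acid, which ties up a second nucleophile".

The flask needs 0.101 M, which is 1.06 times the demand, and at 1.50 min 0.207% of that charge is still free. Read the demand backward for the flask with half this nucleophile: at two per turn, its charge covers 50.4% of the electrophile. That flask reaches more than this, 59.7% at the end of the run.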